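**Retrosynthetic overview** (germacrane numbering, also used for open-chain intermediates)
1. The strategy rests on the α-acetoxy ketone in the ten-membered carbocycle. The C1 carbonyl carbon and C10, which bears CH3 and OAc, are direct ring neighbours, so the pair is treated as an oxidised, acetylated 1,10-diol.
2. The diol is cut at C1–C10 by a reductive pinacol coupling of two electrophilic carbons. This gives a seco C1 aldehyde / C10 methyl ketone whose two arms sit on C6 and C7 of a trans γ-lactone.
3. The seco compound is built linearly. C1–C6 come from (Z)-crotylboration and hydroboration, C7/C11/C12 from asymmetric propiolate addition, C8 from vinyl conjugate addition, C13 from enolate hydroxymethylation, and C9/C10 from methallylboration.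
4. Ring order: the γ-lactone (as a butenolide) is made first and the ten-membered carbocycle second. The angelate, the exocyclic methylene and the free C3 hydroxyl are introduced only after ring closure.

Key step: step 17

Assumption: the ProPhenol antipode named in step 6 follows the usual facial model of this catalyst. The sense of induction would be checked by Mosher ester analysis of 14, and the other commercial antipode would be used if it proves opposite.

**Step 1**
Reactants: 1 3-(4-methoxybenzyloxy)propan-1-ol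
Product: 2 3-(4-methoxybenzyloxy)propanal
Conditions: TEMPO (10 mol %), PhI(OAc)2 (1.1 equiv), CH2Cl2, rt
Reagents that add atoms: none
Why: The oxoammonium-catalysed (TEMPO/BAIB) oxidation stops at the aldehyde and uses no amine base, so the β-alkoxy aldehyde should not eliminate 4-methoxybenzyl alcohol.

**Step 2**
Reactants: 2 3-(4-methoxybenzyloxy)propanal; 3 cis-2-butene
Product: 7 (3S,4S)-1-(4-methoxybenzyloxy)-4-methylhex-5-en-3-ol, via (Z)-crotylpotassium 4 (not isolated), via (Z)-crotyldiisopinocampheylborane 5 (not isolated), via diisopinocampheylborinate of the adduct 6 (not isolated)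
Conditions: 3, KOt-Bu, n-BuLi, THF, −78 to −45 °C; (+)-Ipc2BOMe [from (−)-α-pinene], −78 °C; BF3·OEt2; 2, −78 °C; then 3 M NaOH, 30% H2O2, rt
Reagents that add atoms: none
Why: In this Brown asymmetric crotylboration the closed chair transition state turns the Z-crotyl geometry into the 3,4-syn relationship, and the Ipc groups from (−)-α-pinene select the aldehyde face that gives 3S,4S.

**Step 3**
Reactants: 7 (3S,4S)-1-(4-methoxybenzyloxy)-4-methylhex-5-en-3-ol
Product: 8 (3S,4S)-3-(tert-butyldimethylsilyloxy)-1-(4-methoxybenzyloxy)-4-methylhex-5-ene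
Conditions: TBSCl, imidazole, DMF, rt
Reagents that add atoms: tert-butyldimethylsilyl chloride, CC(C)(C)[Si](C)(C)Cl
Why: Imidazole-promoted silylation of the only hydroxyl group touches no stereocentre.

**Step 4**
Reactants: 8 (3S,4S)-3-(tert-butyldimethylsilyloxy)-1-(4-methoxybenzyloxy)-4-methylhex-5-ene
Product: 10 (3S,4S)-4-(tert-butyldimethylsilyloxy)-6-(4-methoxybenzyloxy)-3-methylhexan-1-ol, via B-alkyl-9-BBN adduct 9 (not isolated)
Conditions: 9-BBN, THF, 0 °C to rt; then 3 M NaOH, 30% H2O2, 0 °C
Reagents that add atoms: hydrogen peroxide, OO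
Why: Anti-Markovnikov hydroboration–oxidation with bulky 9-BBN puts boron on the terminal carbon (C6) of the monosubstituted alkene, and the oxidation replaces it by hydroxyl without affecting C3 or C4.

**Step 5**
Reactants: 10 (3S,4S)-4-(tert-butyldimethylsilyloxy)-6-(4-methoxybenzyloxy)-3-methylhexan-1-ol
Product: 11 (3S,4S)-4-(tert-butyldimethylsilyloxy)-6-(4-methoxybenzyloxy)-3-methylhexanal (C6 aldehyde)
Conditions: TEMPO (10 mol %), PhI(OAc)2, CH2Cl2, rt
Reagents that add atoms: none
Why: TEMPO/BAIB oxidation of the primary alcohol stops at the aldehyde, whose α-carbon (C5) is a CH2 group, so no stereocentre can epimerise.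

**Step 6**
Reactants: 11 C6 aldehyde; 12 methyl propiolate
Product: 14 methyl (4R,6S,7S)-7-(tert-butyldimethylsilyloxy)-4-hydroxy-9-(4-methoxybenzyloxy)-6-methylnon-2-ynoate, via methyl 3-(methylzincio)propiolate 13 (not isolated)
Conditions: 12 (3 equiv), Me2Zn (3 equiv), (S,S)-ProPhenol (20 mol %), Ph3P=O (40 mol %), toluene, 0–4 °C; aq. NH4Cl
Reagents that add atoms: none
Why: The dinuclear zinc–amino alcohol (ProPhenol) catalysed asymmetric alkynylation should deliver the zinc propiolate to the Si face of the aldehyde under catalyst control to set 6R, and any C6 epimer is a diastereomer that chromatography can remove.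

**Step 7**
Reactants: 14 γ-hydroxy ynoate
Product: 16 (3S,4S,6R)-butenolide = (5R)-5-[(2S,3S)-3-(tert-butyldimethylsilyloxy)-5-(4-methoxybenzyloxy)-2-methylpentyl]furan-2(5H)-one, via (Z)-γ-hydroxy enoate 15 (not isolated)
Conditions: H2 (1 atm), Lindlar catalyst, quinoline, EtOAc, rt; filter; then PPTS (cat.), CH2Cl2, rt
Reagents that add atoms: none
Why: Lindlar semihydrogenation gives the Z-enoate, in which the C6 hydroxyl and the ester lie cis and close by transesterification to the butenolide with loss of methanol, leaving C6 unchanged.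

**Step 8**
Reactants: 16 butenolide; 17 vinylmagnesium bromide
Product: 19 (3S,4S,6R,7R)-6,7-trans 7-vinyl γ-lactone, via trimethylsilyl ketene acetal 18 (not isolated)
Conditions: 17 (1.5 equiv), CuBr·SMe2 (15 mol %), TMSCl (2 equiv), THF, −78 °C; then sat. aq. NH4Cl, rt
Reagents that add atoms: none
Why: In this copper-catalysed, TMSCl-accelerated conjugate addition of a Grignard reagent the vinyl group should enter C7 on the butenolide face opposite the C6 side chain, giving the 6,7-trans lactone.

**Step 9**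
Reactants: 19 7-vinyl γ-lactone
Product: 21 (3S,4S,6R,7S,11R)-11-hydroxymethyl-7-vinyl γ-lactone (6,7-trans and 7,11-trans), via lithium lactone enolate 20 (not isolated)
Conditions: LDA (1.1 equiv), THF, −78 °C; monomeric CH2O (THF solution from cracked paraformaldehyde), −78 to −40 °C; AcOH, −78 °C
Reagents that add atoms: formaldehyde, C=O
Why: Aldol-type hydroxymethylation of the lactone enolate should occur on the face opposite the neighbouring C7 vinyl group (7,11-trans), and this centre is removed again in step 23.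

**Step 10**
Reactants: 21 11-hydroxymethyl lactone
Product: 22 (3S,4S,6R,7S,11R)-all-trans 7-vinyl-11-(tert-butyldimethylsilyloxymethyl) γ-lactone
Conditions: TBSCl, imidazole, CH2Cl2, 0 °C to rt
Reagents that add atoms: tert-butyldimethylsilyl chloride, CC(C)(C)[Si](C)(C)Cl
Why: Mild silylation of the only free (primary) hydroxyl group masks C13 as CH2OTBS without enolising the lactone.

**Step 11**
Reactants: 22 vinyl silyloxymethyl lactone
Product: 24 (3S,4S,6R,7S,11R)-C8 aldehyde (7-formyl lactone), via vicinal diol 23 (not isolated)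
Conditions: OsO4 (2 mol %), NaIO4 (4 equiv), 2,6-lutidine (2 equiv), dioxane/H2O 3:1, rt
Reagents that add atoms: osmium tetroxide, O=[Os](=O)(=O)=O; sodium periodate, [Na+].[O-]I(=O)(=O)=O; water, O
Why: Lemieux–Johnson cleavage of the only alkene consumes the diol as it forms, and the lutidine-buffered near-neutral medium should spare the β-acyloxy aldehyde from elimination while C7 stays in its more stable trans,trans arrangement.

**Step 12**
Reactants: 24 C8 aldehyde; 25 2-methylallylmagnesium chloride
Product: 28 (3S,4S,6R,7R,8R,11R)-C8 homoallylic alcohol bearing the methallyl chain, via B-methallyldiisopinocampheylborane 26 (not isolated), via diisopinocampheylborinate of the adduct 27 (not isolated)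
Conditions: 25, (+)-Ipc2BOMe [from (−)-α-pinene], Et2O, −78 °C to rt, Mg salts allowed to settle; 24, Et2O, −78 °C; then pH 7 phosphate buffer, MeOH, 30% H2O2, 0 °C
Reagents that add atoms: none
Why: In this Brown asymmetric methallylboration the Ipc groups from (−)-α-pinene dictate, through a chair transition state, attack on the aldehyde face leading to 8R, and the buffered peroxide work-up avoids the alkoxide conditions that would cause translactonisation to O8.

**Step 13**
Reactants: 28 C8 homoallylic alcohol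
Product: 29 (3S,4S,6R,7S,8R,11R)-C8 triethylsilyl ether with methallyl side chain
Conditions: TESOTf, 2,6-lutidine, CH2Cl2, −78 °C
Reagents that add atoms: triethylsilyl triflate, CC[Si](CC)(CC)OS(=O)(=O)C(F)(F)F
Why: Fast low-temperature silylation with the silyl triflate and a non-nucleophilic base caps the C8 hydroxyl before it can attack the lactone carbonyl.

**Step 14**
Reactants: 29 C8 TES ether
Product: 31 (3S,4S,6R,7S,8R,11R)-C10 methyl ketone with C1 PMB ether, via 1,2-diol of the methallyl unit 30 (not isolated)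
Conditions: OsO4 (2 mol %), NaIO4 (4 equiv), 2,6-lutidine (2 equiv), dioxane/H2O 3:1, rt
Reagents that add atoms: osmium tetroxide, O=[Os](=O)(=O)=O; sodium periodate, [Na+].[O-]I(=O)(=O)=O; water, O
Why: Lemieux–Johnson cleavage of the only C=C (1,1-disubstituted) gives the methyl ketone, and it is done while C1 is still protected so that the sensitive aldehyde is made last.

**Step 15**
Reactants: 31 C10 methyl ketone PMB ether
Product: 32 (3S,4S,6R,7S,8R,11R)-C1 primary alcohol C10 methyl ketone
Conditions: DDQ (1.3 equiv), CH2Cl2/pH 7 buffer 10:1, 0 °C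
Reagents that add atoms: none
Why: DDQ cleaves the electron-rich PMB ether by benzylic hydride abstraction and hemiacetal hydrolysis, and in the buffered two-phase medium the three silyl ethers, the lactone and the ketone should survive.

**Step 16**
Reactants: 32 C1 alcohol C10 ketone
Product: 33 (3S,4S,6R,7S,8R,11R)-seco keto-aldehyde (C1 aldehyde, C10 methyl ketone)
Conditions: Dess–Martin periodinane, CH2Cl2, 0 °C to rt; used at once
Reagents that add atoms: none
Why: The base-free Dess–Martin oxidation should give the β-silyloxy aldehyde without elimination of the C3 silyloxy group.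

**Step 17**
Reactants: 33 seco keto-aldehyde
Product: 34 (1S,3S,4S,6R,7S,8R,10R,11R)-ten-membered 1,10-diol fused to the trans γ-lactone
Conditions: SmI2 (0.1 M in THF, 4 equiv) diluted with degassed THF; 33 in THF added by syringe pump over about 10 h (final about 1 mM), rt; then air, aq. Rochelle salt/NaHCO3
Reagents that add atoms: none
Why: Samarium diiodide transfers one electron to the C1 aldehyde, the more easily reduced of the two carbonyl groups, and the resulting samarium(III) ketyl adds to the C10 ketone held on the same oxophilic metal, after which a second electron and the aqueous quench deliver the diol. The closest known reaction type is the intramolecular pinacol coupling of keto aldehydes with low-valent samarium or titanium, which has served for medium and large carbocycles, so only the substrate is new. One ring is closed, the ten-membered carbocycle, in a 10-exo-trig ketyl-to-carbonyl mode by forming C1–C10 across the existing trans γ-lactone, whose vicinal C6 and C7 arms act as a turn that shortens the end-to-end distance. C10 is controlled by the C8 silyloxy stereocentre: in the dipole-minimised rotamer of the β-silyloxy ketone the ketyl should reach the carbonyl face that places O10 anti to O8 (10R), a bias that the rigid lactone reinforces and that can be tuned through the size of the C8 silyl group, while the metal bridge should favour the cis-diol (1S), a centre that step 18 erases. The step needs cyclisation to win over dimerisation and over plain reduction, which slow addition into excess reagent at millimolar concentration without a proton source should secure. It also needs chemoselectivity, which the substrate provides because lactone and silyl ethers do not react with SmI2 in THF, neither carbonyl has an α-leaving group, and the methylene lactone and the angelate, both ketyl acceptors, are still absent (C13 is carried as CH2OTBS).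

**Step 18**
Reactants: 34 1,10-diol
Product: 35 (3S,4S,6R,7S,8R,10R,11R)-C1 ketone C10 tertiary alcohol (α-ketol)
Conditions: Dess–Martin periodinane, CH2Cl2, 0 °C to rt
Reagents that add atoms: none
Why: Dess–Martin oxidation can act only on the secondary C1 carbinol because the C10 hydroxyl is tertiary, and it removes the C1 stereocentre so that both C1 epimers of the pinacol product converge.

**Step 19**
Reactants: 35 α-ketol
Product: 36 (3S,4S,6R,7S,8R,10R,11R)-C1 ketone C10 acetate
Conditions: Ac2O (10 equiv), DMAP (2 equiv), Et3N (12 equiv), CH2Cl2, 35 °C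
Reagents that add atoms: acetic anhydride, CC(=O)OC(C)=O
Why: DMAP-catalysed acylation should acetylate the only free hydroxyl, since this tertiary carbinol is flanked by an sp2 carbon and is more acidic than an ordinary tertiary alcohol, and C10 keeps its configuration because the C–O bond is not broken.

**Step 20**
Reactants: 36 C1 ketone C10 acetate
Product: 37 (3S,4S,6R,7R,8R,10R,11R)-C8 alcohol
Conditions: PPTS (cat.), MeOH/CH2Cl2 1:1, 0 °C, monitored closely
Reagents that add atoms: none
Why: Acid-catalysed methanolysis distinguishes silyl ethers by bulk at silicon, so the triethylsilyl group should be solvolysed much faster than either tert-butyldimethylsilyl group at 0 °C.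

**Step 21**
Reactants: 37 C8 alcohol; 38 angelic acid
Product: 40 (3S,4S,6R,7S,8R,10R,11R)-C8 angelate with masked methylene, via angelic 2,4,6-trichlorobenzoic anhydride 39 (not isolated)
Conditions: 38 (4 equiv), 2,4,6-trichlorobenzoyl chloride (4 equiv), Et3N (4 equiv), toluene, rt; then 37, toluene, 75 °C, no DMAP
Reagents that add atoms: none
Why: In this Yamaguchi mixed-anhydride esterification the alcohol attacks the less hindered angeloyl carbonyl, and leaving out the nucleophilic catalyst removes the addition–elimination pathway that would turn the Z (angelate) geometry into E.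

**Step 22**
Reactants: 40 C8 angelate
Product: 41 (3S,4S,6R,7S,8R,10R,11R)-C13 primary alcohol
Conditions: HF·pyridine, pyridine, THF, 0 °C
Reagents that add atoms: none
Why: Buffered HF·pyridine should remove the unhindered primary TBS ether much faster than the secondary one at C3, which is shielded by the C4 methyl branch.

**Step 23**
Reactants: 41 C13 primary alcohol
Product: 43 (3S,4S,6R,7S,8R,10R)-α-methylene lactone C3 TBS ether, via C13 mesylate 42 (not isolated)
Conditions: MsCl, Et3N, CH2Cl2, 0 °C; then DBU (1.5 equiv), 0 °C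
Reagents that add atoms: none
Why: Mesylation followed by E1cB elimination through the acidic C11–H expels the good leaving group quickly at 0 °C, well before the poorer C3 silyloxy group β to the ketone can leave, and it removes the C11 centre.

**Step 24**
Reactants: 43 α-methylene lactone C3 TBS ether
Product: 44 CNP0141210.1, (3S,4S,6R,7S,8R,10R)
Conditions: HF·pyridine (excess), MeCN, 0 °C to rt
Reagents that add atoms: none
Why: Mildly acidic fluoride desilylation frees the C3 hydroxyl and avoids basic fluoride sources, which could cause retro-aldol cleavage of the β-hydroxy ketone or addition to the methylene lactone.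

**Compound list**
1 | 3-(4-methoxybenzyloxy)propan-1-ol | OCCCOCc1ccc(OC)cc1 | starting material
2 | 3-(4-methoxybenzyloxy)propanal | O=CCCOCc1ccc(OC)cc1 | intermediate
3 | cis-2-butene | C/C=C\C | starting material
4 | (Z)-crotylpotassium | C/C=C\C[K] | intermediate
5 | (Z)-crotyldiisopinocampheylborane, Ipc from (−)-α-pinene | C/C=C\CB([C@H]1C[C@H]2C[C@@H]([C@@H]1C)C2(C)C)[C@H]3C[C@H]4C[C@@H]([C@@H]3C)C4(C)C | intermediate
6 | diisopinocampheylborinate of alcohol 7 | C=C[C@H](C)[C@@H](OB([C@H]1C[C@H]2C[C@@H]([C@@H]1C)C2(C)C)[C@H]3C[C@H]4C[C@@H]([C@@H]3C)C4(C)C)CCOCc5ccc(OC)cc5 | intermediate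
7 | (3S,4S)-1-(4-methoxybenzyloxy)-4-methylhex-5-en-3-ol (3,4-syn) | C=C[C@H](C)[C@@H](O)CCOCc1ccc(OC)cc1 | intermediate
8 | (3S,4S)-3-(tert-butyldimethylsilyloxy)-1-(4-methoxybenzyloxy)-4-methylhex-5-ene | C=C[C@H](C)[C@@H](O[Si](C)(C)C(C)(C)C)CCOCc1ccc(OC)cc1 | intermediate
9 | B-alkyl-9-BBN adduct of 8 (boron on C6) | C1CCC2CCCC1B2CC[C@H](C)[C@@H](O[Si](C)(C)C(C)(C)C)CCOCc3ccc(OC)cc3 | intermediate
10 | (3S,4S)-4-(tert-butyldimethylsilyloxy)-6-(4-methoxybenzyloxy)-3-methylhexan-1-ol | OCC[C@H](C)[C@@H](O[Si](C)(C)C(C)(C)C)CCOCc1ccc(OC)cc1 | intermediate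
11 | (3S,4S)-4-(tert-butyldimethylsilyloxy)-6-(4-methoxybenzyloxy)-3-methylhexanal (C6 aldehyde) | O=CC[C@H](C)[C@@H](O[Si](C)(C)C(C)(C)C)CCOCc1ccc(OC)cc1 | intermediate
12 | methyl propiolate | C#CC(=O)OC | starting material
13 | methyl 3-(methylzincio)propiolate | C[Zn]C#CC(=O)OC | intermediate
14 | methyl (4R,6S,7S)-7-(tert-butyldimethylsilyloxy)-4-hydroxy-9-(4-methoxybenzyloxy)-6-methylnon-2-ynoate | COC(=O)C#C[C@H](O)C[C@H](C)[C@@H](O[Si](C)(C)C(C)(C)C)CCOCc1ccc(OC)cc1 | intermediate
15 | methyl (2Z,4R,6S,7S)-7-(tert-butyldimethylsilyloxy)-4-hydroxy-9-(4-methoxybenzyloxy)-6-methylnon-2-enoate | COC(=O)/C=C\[C@H](O)C[C@H](C)[C@@H](O[Si](C)(C)C(C)(C)C)CCOCc1ccc(OC)cc1 | intermediate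
16 | (5R)-5-[(2S,3S)-3-(tert-butyldimethylsilyloxy)-5-(4-methoxybenzyloxy)-2-methylpentyl]furan-2(5H)-one | O=C1C=C[C@@H](C[C@H](C)[C@@H](O[Si](C)(C)C(C)(C)C)CCOCc2ccc(OC)cc2)O1 | intermediate
17 | vinylmagnesium bromide | C=C[Mg]Br | starting material
18 | trimethylsilyl ketene acetal of lactone 19 | C=C[C@H]1C=C(O[Si](C)(C)C)O[C@@H]1C[C@H](C)[C@@H](O[Si](C)(C)C(C)(C)C)CCOCc2ccc(OC)cc2 | intermediate
19 | (3S,4S,6R,7R)-6,7-trans 7-vinyl γ-lactone | C=C[C@H]1CC(=O)O[C@@H]1C[C@H](C)[C@@H](O[Si](C)(C)C(C)(C)C)CCOCc2ccc(OC)cc2 | intermediate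
20 | lithium enolate of lactone 19 | C=C[C@H]1C=C(O[Li])O[C@@H]1C[C@H](C)[C@@H](O[Si](C)(C)C(C)(C)C)CCOCc2ccc(OC)cc2 | intermediate
21 | (3S,4S,6R,7S,11R)-11-hydroxymethyl-7-vinyl γ-lactone, all-trans | C=C[C@H]1[C@H](CO)C(=O)O[C@@H]1C[C@H](C)[C@@H](O[Si](C)(C)C(C)(C)C)CCOCc2ccc(OC)cc2 | intermediate
22 | (3S,4S,6R,7S,11R)-11-(tert-butyldimethylsilyloxymethyl)-7-vinyl γ-lactone, all-trans | C=C[C@H]1[C@H](CO[Si](C)(C)C(C)(C)C)C(=O)O[C@@H]1C[C@H](C)[C@@H](O[Si](C)(C)C(C)(C)C)CCOCc2ccc(OC)cc2 | intermediate
23 | vicinal diol from the vinyl group of 22 (epimers at the new carbinol) | OCC(O)[C@H]1[C@H](CO[Si](C)(C)C(C)(C)C)C(=O)O[C@@H]1C[C@H](C)[C@@H](O[Si](C)(C)C(C)(C)C)CCOCc2ccc(OC)cc2 | intermediate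
24 | (3S,4S,6R,7S,11R)-C8 aldehyde (7-formyl lactone) | O=C[C@H]1[C@H](CO[Si](C)(C)C(C)(C)C)C(=O)O[C@@H]1C[C@H](C)[C@@H](O[Si](C)(C)C(C)(C)C)CCOCc2ccc(OC)cc2 | intermediate
25 | 2-methylallylmagnesium chloride | C=C(C)C[Mg]Cl | starting material
26 | B-methallyldiisopinocampheylborane, Ipc from (−)-α-pinene | C=C(C)CB([C@H]1C[C@H]2C[C@@H]([C@@H]1C)C2(C)C)[C@H]3C[C@H]4C[C@@H]([C@@H]3C)C4(C)C | intermediate
27 | diisopinocampheylborinate of alcohol 28 | C=C(C)C[C@@H](OB([C@H]1C[C@H]2C[C@@H]([C@@H]1C)C2(C)C)[C@H]3C[C@H]4C[C@@H]([C@@H]3C)C4(C)C)[C@H]5[C@H](CO[Si](C)(C)C(C)(C)C)C(=O)O[C@@H]5C[C@H](C)[C@@H](O[Si](C)(C)C(C)(C)C)CCOCc6ccc(OC)cc6 | intermediate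
28 | (3S,4S,6R,7R,8R,11R)-C8 homoallylic alcohol with methallyl chain | C=C(C)C[C@@H](O)[C@H]1[C@H](CO[Si](C)(C)C(C)(C)C)C(=O)O[C@@H]1C[C@H](C)[C@@H](O[Si](C)(C)C(C)(C)C)CCOCc2ccc(OC)cc2 | intermediate
29 | (3S,4S,6R,7S,8R,11R)-C8 triethylsilyl ether with methallyl chain | C=C(C)C[C@@H](O[Si](CC)(CC)CC)[C@H]1[C@H](CO[Si](C)(C)C(C)(C)C)C(=O)O[C@@H]1C[C@H](C)[C@@H](O[Si](C)(C)C(C)(C)C)CCOCc2ccc(OC)cc2 | intermediate
30 | 1,2-diol from the methallyl alkene of 29 (epimers at the new carbinol) | OCC(C)(O)C[C@@H](O[Si](CC)(CC)CC)[C@H]1[C@H](CO[Si](C)(C)C(C)(C)C)C(=O)O[C@@H]1C[C@H](C)[C@@H](O[Si](C)(C)C(C)(C)C)CCOCc2ccc(OC)cc2 | intermediate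
31 | (3S,4S,6R,7S,8R,11R)-C10 methyl ketone, C1 PMB ether | CC(=O)C[C@@H](O[Si](CC)(CC)CC)[C@H]1[C@H](CO[Si](C)(C)C(C)(C)C)C(=O)O[C@@H]1C[C@H](C)[C@@H](O[Si](C)(C)C(C)(C)C)CCOCc2ccc(OC)cc2 | intermediate
32 | (3S,4S,6R,7S,8R,11R)-C10 methyl ketone, C1 primary alcohol | CC(=O)C[C@@H](O[Si](CC)(CC)CC)[C@H]1[C@H](CO[Si](C)(C)C(C)(C)C)C(=O)O[C@@H]1C[C@H](C)[C@@H](O[Si](C)(C)C(C)(C)C)CCO | intermediate
33 | (3S,4S,6R,7S,8R,11R)-seco keto-aldehyde | CC(=O)C[C@@H](O[Si](CC)(CC)CC)[C@H]1[C@H](CO[Si](C)(C)C(C)(C)C)C(=O)O[C@@H]1C[C@H](C)[C@@H](O[Si](C)(C)C(C)(C)C)CC=O | intermediate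
34 | (1S,3S,4S,6R,7S,8R,10R,11R)-ten-membered cis-1,10-diol | CC(C)(C)[Si](C)(C)OC[C@@H]1C(=O)O[C@@H]2C[C@H](C)[C@@H](O[Si](C)(C)C(C)(C)C)C[C@H](O)[C@](C)(O)C[C@@H](O[Si](CC)(CC)CC)[C@@H]12 | intermediate
35 | (3S,4S,6R,7S,8R,10R,11R)-C1 ketone C10 tertiary alcohol | CC(C)(C)[Si](C)(C)OC[C@@H]1C(=O)O[C@@H]2C[C@H](C)[C@@H](O[Si](C)(C)C(C)(C)C)CC(=O)[C@](C)(O)C[C@@H](O[Si](CC)(CC)CC)[C@@H]12 | intermediate
36 | (3S,4S,6R,7S,8R,10R,11R)-C1 ketone C10 acetate | CC(C)(C)[Si](C)(C)OC[C@@H]1C(=O)O[C@@H]2C[C@H](C)[C@@H](O[Si](C)(C)C(C)(C)C)CC(=O)[C@](C)(OC(C)=O)C[C@@H](O[Si](CC)(CC)CC)[C@@H]12 | intermediate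
37 | (3S,4S,6R,7R,8R,10R,11R)-C8 alcohol | CC(C)(C)[Si](C)(C)OC[C@@H]1C(=O)O[C@@H]2C[C@H](C)[C@@H](O[Si](C)(C)C(C)(C)C)CC(=O)[C@](C)(OC(C)=O)C[C@@H](O)[C@@H]12 | intermediate
38 | angelic acid, (Z)-2-methylbut-2-enoic acid | C/C=C(/C)C(=O)O | starting material
39 | angelic 2,4,6-trichlorobenzoic anhydride | C/C=C(/C)C(=O)OC(=O)c1c(Cl)cc(Cl)cc1Cl | intermediate
40 | (3S,4S,6R,7S,8R,10R,11R)-C8 angelate with C13 as CH2OTBS | CC(C)(C)[Si](C)(C)OC[C@@H]1C(=O)O[C@@H]2C[C@H](C)[C@@H](O[Si](C)(C)C(C)(C)C)CC(=O)[C@](C)(OC(C)=O)C[C@@H](OC(=O)/C(C)=C\C)[C@@H]12 | intermediate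
41 | (3S,4S,6R,7S,8R,10R,11R)-C13 primary alcohol | OC[C@@H]1C(=O)O[C@@H]2C[C@H](C)[C@@H](O[Si](C)(C)C(C)(C)C)CC(=O)[C@](C)(OC(C)=O)C[C@@H](OC(=O)/C(C)=C\C)[C@@H]12 | intermediate
42 | C13 mesylate of 41 | CS(=O)(=O)OC[C@@H]1C(=O)O[C@@H]2C[C@H](C)[C@@H](O[Si](C)(C)C(C)(C)C)CC(=O)[C@](C)(OC(C)=O)C[C@@H](OC(=O)/C(C)=C\C)[C@@H]12 | intermediate
43 | (3S,4S,6R,7S,8R,10R)-α-methylene lactone, C3 TBS ether | C=C1C(=O)O[C@@H]2C[C@H](C)[C@@H](O[Si](C)(C)C(C)(C)C)CC(=O)[C@](C)(OC(C)=O)C[C@@H](OC(=O)/C(C)=C\C)[C@@H]12 | intermediate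
44 | CNP0141210.1, (3S,4S,6R,7S,8R,10R) | C=C1C(=O)O[C@@H]2C[C@H](C)[C@@H](O)CC(=O)[C@](C)(OC(C)=O)C[C@@H](OC(=O)/C(C)=C\C)[C@@H]12 | target

**Total step count:** 24. **Longest linear sequence:** 24 steps (1 to 44).

**Steps most likely to fail**

*Step 17 (pinacol macrocyclisation).* Dimerisation or plain reduction of the aldehyde may outrun the entropically and transannularly disfavoured ten-membered closure. Facial selectivity at C10 may be poor. The samarium alkoxides may also trigger silyl migration.

*Step 21 (angelate esterification).* Acylation of the hindered C8 hydroxyl may be slow at the temperature required. That leaves time for four side processes: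
- transannular hemiketalisation onto the C1 ketone;
- 1,3-migration of the acetyl group from O10 to O8;
- translactonisation toward O8;
- Z-to-E isomerisation of the activated acyl group.

The fallback sets out from 37 and comes back at 40. It builds the Z-alkene on the ester instead of transferring it. Steglich coupling (DCC, cat. DMAP, CH2Cl2, rt) with the small acid 2-[bis(2,2,2-trifluoroethoxy)phosphoryl]propanoic acid would give the C8 phosphonopropionate F1. Still–Gennari olefination (KHMDS, 1.0 equiv, 18-crown-6, THF, −78 °C, then acetaldehyde) would then give the Z-trisubstituted enoate 40.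

*Step 19 (acetylation of the tertiary α-ketol).* Acylation may be sluggish. Forcing basic conditions may start β-elimination of the C3 silyloxy group or α-ketol rearrangement.

The fallback sets out from 34 and comes back at 36. It places the acetyl group before the oxidation.
- Trimethyl orthoacetate with catalytic PPTS (CH2Cl2, rt) would give the cyclic 1,10-orthoacetate F2.
- Brief hydrolysis with aqueous acetic acid at 0 °C, an opening that leaves the acyl group on the more hindered oxygen, would give the C10 acetate C1 alcohol F3.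
- Dess–Martin oxidation of the free secondary C1 carbinol would give 36.

**Further compounds**
F1 | step 21 | C8 2-[bis(2,2,2-trifluoroethoxy)phosphoryl]propanoate (epimers at the phosphonate carbon) | CC(C)(C)[Si](C)(C)OC[C@@H]1C(=O)O[C@@H]2C[C@H](C)[C@@H](O[Si](C)(C)C(C)(C)C)CC(=O)[C@](C)(OC(C)=O)C[C@@H](OC(=O)C(C)P(=O)(OCC(F)(F)F)OCC(F)(F)F)[C@@H]12
F2 | step 19 | cyclic 1,10-orthoacetate (epimers at the orthoester carbon) | CC(C)(C)[Si](C)(C)OC[C@@H]1C(=O)O[C@@H]2C[C@H](C)[C@@H](O[Si](C)(C)C(C)(C)C)C[C@@H]3OC(C)(OC)O[C@]3(C)C[C@@H](O[Si](CC)(CC)CC)[C@@H]12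
F3 | step 19 | C10 acetate C1 alcohol | CC(C)(C)[Si](C)(C)OC[C@@H]1C(=O)O[C@@H]2C[C@H](C)[C@@H](O[Si](C)(C)C(C)(C)C)C[C@H](O)[C@](C)(OC(C)=O)C[C@@H](O[Si](CC)(CC)CC)[C@@H]12
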